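How long should I stir the flask to catch the most target, and how much will there be?

- Sunday's: substrate 0.80 M; gas phase 17 mM (held); run made earlier
- flask: substrate 0.40 M; gas phase 17 mM (held); time 2.5 d

1. the moment within 2.5 d at which there is most target
2. the amount of target, in percent of the substrate charged, at that time

- the earlier runs were read with a standard deviation of 1 percentage point
- at the start none of the gas phase is in solution

Sunday's run (percent of the substrate charged)

| time / h | target / % | substrate / % |
|---|---|---|
| 1.50 | 26.1 | 69.4 |
| 3.00 | 37.7 | 46.0 |
| 5.00 | 40.6 | 22.1 |
| 6.00 | 34.6 | 13.6 |

(standard deviation of a reading: 1 percentage point)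

I read this table row by row. I suppose that each substrate lost takes one gas, and that whatever is missing from substrate plus target went on to over-reacted product and took a second. Twice the substrate lost, minus the target, times the charge, over the time, is then the gas taken per litre and hour. The rows give 0.187 M h⁻¹, 0.187 M h⁻¹, 0.184 M h⁻¹ and 0.184 M h⁻¹, level within the scatter, while c(substrate) falls from 0.555 M to 0.109 M. I call the last figure the uptake U.

A rate that ignores c(substrate) and c(target) is zero order in both. The concentration that orders it is c(dissolved gas), which I take to stay far below saturation during these readings, with the crossing from the gas phase as rate-limiting step. The flask's 0.40 M lies inside that range and its gas phase is held at the same 17 mM, so I keep U. If both steps draw on the same dissolved gas, target follows one curve in gas taken per substrate charged.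

Interpolating the slope of the target column to zero puts Sunday's top at 4.29 h, which is 0.989 gas per substrate. The flask reaches that at 0.0894 d, and I expect Sunday's height, whose highest reading is 40.6%.

The forecast says 41.5% at 0.122 d, later than my time, holding that “the peak should not depend on charge”.

The flask gives 41.3% at 0.0865 d.

    gas phase ⇌ dissolved gas, rate k1*(csat - [dissolved gas]) (kL = 0.180 min⁻¹)
    substrate + dissolved gas → target (k = 37.0 M⁻¹ min⁻¹)
    dissolved gas + target → over-reacted product (k = 29.0 M⁻¹ min⁻¹)
    dissolved gas → decomposed reagent (k = 0.00740 min⁻¹)

At that time the flask holds c(dissolved gas) of 3.13 × 10⁻⁴ M, far below 17 mM. With 32.4% substrate and 26.2% over-reacted product, its uptake, averaged from the start up to that time, comes to 0.181 M h⁻¹, close to U. The neighbour flask at 0.16 M also tops at 41.3%. The largest single effect on that height is the loss of target to over-reacted product: with this step taken away, the flask's highest target is 100% instead of 41.3%.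

The readings are calculated for an exercise.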